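**Retrosynthetic overview**
1. Target ⇒ (global O-debenzylation) tribenzyl ether ⇒ (B-alkyl Suzuki–Miyaura, C3'–CH2 bond) 3'-bromoflavonol dibenzyl ether + (S)-4-(benzyloxy)-3-methylbut-1-ene.
2. Alkene ⇒ (Wittig, redox, O-benzylation) (R)-Roche ester ⇒ ene-reductase reduction of achiral methyl 2-(hydroxymethyl)acrylate, which sets the only stereocentre.
3. 3-OH ⇒ C2=C3 epoxidation of the flavone. 5-OMe ⇒ chelation-controlled 5-O-debenzylation and methylation of a 5,7-bis(benzyloxy)-6-methoxyflavone.
4. Flavone ⇒ 2'-hydroxychalcone ⇒ (Claisen–Schmidt) 3-bromo-4-methoxybenzaldehyde + an o-hydroxyacetophenone. The acetophenone comes from symmetric 3,5-bis(benzyloxy)-4-methoxyphenol, so ortho-functionalisation has one possible outcome.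
5. Ring order: rings A and B are bought as benzene rings. Ring C (the pyranone) is the only ring formed, by oxidative cyclisation of the chalcone.

Assumption: the three starting materials are catalogue chemicals, the ene-reductase is picked from a commercial Old Yellow Enzyme panel, and DMDO is prepared beforehand as an acetone solution.

**Fragment 1 (side chain)**

Step 1
Reactants: 1 methyl 2-(hydroxymethyl)acrylate
Product: 2 methyl (R)-3-hydroxy-2-methylpropanoate
Conditions: ene-reductase (FMN-dependent, Old Yellow Enzyme family), NAD+ (cat.), formate dehydrogenase, HCO2Na, Tris·HCl buffer pH 7.5, 30 °C, 24 h; NaCl, EtOAc extraction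
Reagents that add atoms: none
Why: Asymmetric bioreduction of an activated C=C bond, in which the reduced flavin delivers hydride to the terminal =CH2 carbon and an active-site tyrosine protonates Cα from the opposite face, giving the (R)-ester in >99% ee for this substrate class while formate dehydrogenase recycles NADH.

Step 2
Reactants: 2 methyl (R)-3-hydroxy-2-methylpropanoate
Product: 3 methyl (R)-3-(benzyloxy)-2-methylpropanoate
Conditions: BnOC(=NH)CCl3, TfOH (cat.), CH2Cl2/cyclohexane, 0 °C to rt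
Reagents that add atoms: benzyl 2,2,2-trichloroacetimidate, N=C(OCc1ccccc1)C(Cl)(Cl)Cl
Why: Acid-catalysed trichloroacetimidate O-benzylation needs no base, so the β-hydroxy ester neither epimerises at Cα nor eliminates.

Step 3
Reactants: 3 methyl (R)-3-(benzyloxy)-2-methylpropanoate
Product: 4 (S)-3-(benzyloxy)-2-methylpropan-1-ol
Conditions: LiAlH4, THF, 0 °C; aqueous work-up
Reagents that add atoms: none
Why: Hydride reduction of the ester touches no bond at the stereocentre, and the descriptor becomes S only through the change in CIP priorities.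

Step 4
Reactants: 4 (S)-3-(benzyloxy)-2-methylpropan-1-ol
Product: 5 (R)-3-(benzyloxy)-2-methylpropanal
Conditions: TEMPO (10 mol %), PhI(OAc)2, CH2Cl2, rt; used crude at once
Reagents that add atoms: none
Why: Oxoammonium-catalysed alcohol oxidation stops at the aldehyde under near-neutral conditions, which keeps the epimerisable α-centre intact.

Step 5
Reactants: 5 (R)-3-(benzyloxy)-2-methylpropanal
Product: 6 (S)-{[(2-methylbut-3-en-1-yl)oxy]methyl}benzene
Conditions: Ph3PCH3Br (1.3 equiv), NaN(SiMe3)2 (1.2 equiv), THF, 0 °C; then 5, −78 °C to rt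
Reagents that add atoms: methyltriphenylphosphonium bromide, C[P+](c1ccccc1)(c1ccccc1)c1ccccc1.[Br-]
Why: Wittig methylenation with the non-stabilised ylide (no excess base) is faster than enolisation at low temperature, so the configuration is kept (S by CIP).

**Fragment 2 (bromoflavonol)**

Step 6
Reactants: 7 methyl 3,5-dihydroxy-4-methoxybenzoate
Product: 8 methyl 3,5-bis(benzyloxy)-4-methoxybenzoate
Conditions: BnBr (2.4 equiv), K2CO3, DMF, 60 °C
Reagents that add atoms: benzyl bromide, BrCc1ccccc1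
Why: Williamson ether synthesis on two equivalent phenols proceeds cleanly and leaves the methyl ester untouched.

Step 7
Reactants: 8 methyl 3,5-bis(benzyloxy)-4-methoxybenzoate
Product: 9 [3,5-bis(benzyloxy)-4-methoxyphenyl]methanol
Conditions: LiAlH4, THF, 0 °C to rt; aqueous work-up
Reagents that add atoms: none
Why: Hydride reduction of a benzoate ester gives the benzylic alcohol, and aryl benzyl and methyl ethers are inert to it.

Step 8
Reactants: 9 [3,5-bis(benzyloxy)-4-methoxyphenyl]methanol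
Product: 10 3,5-bis(benzyloxy)-4-methoxybenzaldehyde
Conditions: MnO2 (activated, excess), CH2Cl2, rt
Reagents that add atoms: none
Why: Heterogeneous MnO2 oxidation is selective for benzylic alcohols and does not go on to the acid.

Step 9
Reactants: 10 3,5-bis(benzyloxy)-4-methoxybenzaldehyde
Product: 12 3,5-bis(benzyloxy)-4-methoxyphenol, via aryl formate 11 (not isolated)
Conditions: mCPBA (1.3 equiv), CH2Cl2, 0 °C to rt; then K2CO3 (cat.), MeOH, rt
Reagents that add atoms: mCPBA, OOC(=O)c1cccc(Cl)c1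
Why: In this Baeyer–Villiger (Dakin-type) oxidation the electron-rich trialkoxyaryl group migrates in preference to hydrogen, and mild methanolysis of the formate frees the phenol.

Step 10
Reactants: 12 3,5-bis(benzyloxy)-4-methoxyphenol
Product: 13 2,4-bis(benzyloxy)-6-hydroxy-3-methoxybenzaldehyde
Conditions: MgCl2, Et3N, (CH2O)n, THF, reflux; 1 M HCl work-up
Reagents that add atoms: paraformaldehyde (as formaldehyde), C=O
Why: In the Casnati–Skattebøl ortho-formylation the magnesium phenoxide directs formaldehyde only ortho to OH and a second formaldehyde accepts the hydride; the two ortho sites are equivalent by symmetry, and these non-acidic conditions spare the benzyl ethers that Friedel–Crafts Lewis acids would endanger.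

Step 11
Reactants: 13 2,4-bis(benzyloxy)-6-hydroxy-3-methoxybenzaldehyde
Product: 14 3,5-bis(benzyloxy)-2-(1-hydroxyethyl)-4-methoxyphenol (racemic)
Conditions: MeMgBr (2.5 equiv), THF, 0 °C; aqueous work-up, used without chromatography
Reagents that add atoms: methylmagnesium bromide, C[Mg]Br
Why: Grignard 1,2-addition occurs after the first equivalent has deprotonated the phenol, and the carbinol centre forms racemic and is erased in step 12.

Step 12
Reactants: 14 3,5-bis(benzyloxy)-2-(1-hydroxyethyl)-4-methoxyphenol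
Product: 15 1-[2,4-bis(benzyloxy)-6-hydroxy-3-methoxyphenyl]ethan-1-one
Conditions: MnO2 (activated, excess), CH2Cl2, rt
Reagents that add atoms: none
Why: MnO2 oxidation of the electron-rich secondary benzylic alcohol gives the o-hydroxyacetophenone, which is stabilised by its internal hydrogen bond.

Step 13
Reactants: 15 1-[2,4-bis(benzyloxy)-6-hydroxy-3-methoxyphenyl]ethan-1-one; 16 3-bromo-4-methoxybenzaldehyde
Product: 17 (E)-1-[2,4-bis(benzyloxy)-6-hydroxy-3-methoxyphenyl]-3-(3-bromo-4-methoxyphenyl)prop-2-en-1-one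
Conditions: KOH, EtOH/H2O, rt, 48 h; then dilute HCl
Reagents that add atoms: none
Why: In this Claisen–Schmidt condensation only the ketone can enolise, and E1cB dehydration gives the conjugated (E)-chalcone.

Step 14
Reactants: 17 (E)-chalcone
Product: 18 5,7-bis(benzyloxy)-2-(3-bromo-4-methoxyphenyl)-6-methoxy-4H-chromen-4-one
Conditions: I2 (10 mol %), DMSO, 130 °C, 3 h
Reagents that add atoms: none
Why: Iodine-catalysed oxidative cyclisation of a 2'-hydroxychalcone (DMSO as terminal oxidant) closes ring C, and only one regioisomer is possible because only one phenol is free.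

Step 15
Reactants: 18 5,7-bis(benzyloxy)-2-(3-bromo-4-methoxyphenyl)-6-methoxy-4H-chromen-4-one
Product: 19 7-(benzyloxy)-2-(3-bromo-4-methoxyphenyl)-5-hydroxy-6-methoxy-4H-chromen-4-one
Conditions: BCl3 (1.2 equiv), CH2Cl2, −78 °C, 1 h; then H2O
Reagents that add atoms: none
Why: In this chelation-controlled Lewis-acid ether cleavage, BCl3 bound to C4=O forms a six-membered chelate with the peri 5-oxygen, so at −78 °C only that benzyl group leaves while 7-OBn and the methyl ethers stay.

Step 16
Reactants: 19 7-(benzyloxy)-2-(3-bromo-4-methoxyphenyl)-5-hydroxy-6-methoxy-4H-chromen-4-one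
Product: 20 7-(benzyloxy)-2-(3-bromo-4-methoxyphenyl)-5,6-dimethoxy-4H-chromen-4-one
Conditions: MeI (excess), K2CO3, DMF, 45 °C
Reagents that add atoms: iodomethane, CI
Why: Williamson O-methylation has only one free phenol to act on, and excess MeI with gentle heating overcomes the hydrogen bond to C4=O.

Step 17
Reactants: 20 7-(benzyloxy)-2-(3-bromo-4-methoxyphenyl)-5,6-dimethoxy-4H-chromen-4-one
Product: 22 7-(benzyloxy)-2-(3-bromo-4-methoxyphenyl)-3-hydroxy-5,6-dimethoxy-4H-chromen-4-one, via flavone epoxide 21 (not isolated)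
Conditions: DMDO (acetone solution, 3 equiv), CH2Cl2, 0 °C to rt; then p-TsOH (cat.)
Reagents that add atoms: dimethyldioxirane, CC1(C)OO1
Why: Dioxirane epoxidation of the enol-ether-like C2=C3 bond followed by acid-catalysed epoxide opening with loss of the C3 proton gives the flavonol, so the transient racemic epoxide centres vanish.

Step 18
Reactants: 22 7-(benzyloxy)-2-(3-bromo-4-methoxyphenyl)-3-hydroxy-5,6-dimethoxy-4H-chromen-4-one
Product: 23 3,7-bis(benzyloxy)-2-(3-bromo-4-methoxyphenyl)-5,6-dimethoxy-4H-chromen-4-one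
Conditions: BnBr, K2CO3, DMF, rt to 50 °C
Reagents that add atoms: benzyl bromide, BrCc1ccccc1
Why: Williamson benzylation masks the metal-chelating 3-OH before the palladium step, using a group that leaves together with the others at the end.

**Union and end game**

Step 19
Reactants: 6 (S)-{[(2-methylbut-3-en-1-yl)oxy]methyl}benzene; 23 3,7-bis(benzyloxy)-2-(3-bromo-4-methoxyphenyl)-5,6-dimethoxy-4H-chromen-4-one
Product: 25 3,7-bis(benzyloxy)-2-{3-[(3S)-4-(benzyloxy)-3-methylbutyl]-4-methoxyphenyl}-5,6-dimethoxy-4H-chromen-4-one, via B-alkyl-9-BBN borane 24 (not isolated)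
Conditions: 6 (1.5 equiv), 9-BBN-H (1.45 equiv), THF, 0 °C to rt; then 23, PdCl2(dppf) (5 mol %), Cs2CO3, DMF/H2O, 60 °C
Reagents that add atoms: none
Why: Anti-Markovnikov hydroboration of the terminal alkene followed by B-alkyl Suzuki–Miyaura coupling (oxidative addition of the aryl bromide to zerovalent palladium) forms the sp3–sp2 bond two carbons away from the stereocentre, which is not involved.

Step 20
Reactants: 25 3,7-bis(benzyloxy)-2-{3-[(3S)-4-(benzyloxy)-3-methylbutyl]-4-methoxyphenyl}-5,6-dimethoxy-4H-chromen-4-one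
Product: 26 3,7-dihydroxy-2-{3-[(3S)-4-hydroxy-3-methylbutyl]-4-methoxyphenyl}-5,6-dimethoxy-4H-chromen-4-one
Conditions: H2 (1 atm), 10% Pd/C, EtOAc/MeOH, rt
Reagents that add atoms: none
Why: Catalytic hydrogenolysis removes the two aryl benzyl ethers and the alkyl benzyl ether in one operation, while the flavonol enone, the methyl ethers and the stereocentre are untouched.

**Compound list**

| No. | Name | SMILES | Role |
|---|---|---|---|
| 1 | methyl 2-(hydroxymethyl)acrylate | C=C(CO)C(=O)OC | starting material |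
| 2 | methyl (R)-3-hydroxy-2-methylpropanoate | COC(=O)[C@H](C)CO | intermediate |
| 3 | methyl (R)-3-(benzyloxy)-2-methylpropanoate | COC(=O)[C@H](C)COCc1ccccc1 | intermediate |
| 4 | (S)-3-(benzyloxy)-2-methylpropan-1-ol | OC[C@H](C)COCc1ccccc1 | intermediate |
| 5 | (R)-3-(benzyloxy)-2-methylpropanal | O=C[C@H](C)COCc1ccccc1 | intermediate |
| 6 | (S)-{[(2-methylbut-3-en-1-yl)oxy]methyl}benzene | C=C[C@H](C)COCc1ccccc1 | intermediate |
| 7 | methyl 3,5-dihydroxy-4-methoxybenzoate | COC(=O)c1cc(O)c(OC)c(O)c1 | starting material |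
| 8 | methyl 3,5-bis(benzyloxy)-4-methoxybenzoate | COC(=O)c1cc(OCc2ccccc2)c(OC)c(OCc2ccccc2)c1 | intermediate |
| 9 | [3,5-bis(benzyloxy)-4-methoxyphenyl]methanol | OCc1cc(OCc2ccccc2)c(OC)c(OCc2ccccc2)c1 | intermediate |
| 10 | 3,5-bis(benzyloxy)-4-methoxybenzaldehyde | O=Cc1cc(OCc2ccccc2)c(OC)c(OCc2ccccc2)c1 | intermediate |
| 11 | 3,5-bis(benzyloxy)-4-methoxyphenyl formate | O=COc1cc(OCc2ccccc2)c(OC)c(OCc2ccccc2)c1 | intermediate (not isolated) |
| 12 | 3,5-bis(benzyloxy)-4-methoxyphenol | Oc1cc(OCc2ccccc2)c(OC)c(OCc2ccccc2)c1 | intermediate |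
| 13 | 2,4-bis(benzyloxy)-6-hydroxy-3-methoxybenzaldehyde | O=Cc1c(O)cc(OCc2ccccc2)c(OC)c1OCc1ccccc1 | intermediate |
| 14 | 3,5-bis(benzyloxy)-2-(1-hydroxyethyl)-4-methoxyphenol (racemic) | CC(O)c1c(O)cc(OCc2ccccc2)c(OC)c1OCc1ccccc1 | intermediate |
| 15 | 1-[2,4-bis(benzyloxy)-6-hydroxy-3-methoxyphenyl]ethan-1-one | CC(=O)c1c(O)cc(OCc2ccccc2)c(OC)c1OCc1ccccc1 | intermediate |
| 16 | 3-bromo-4-methoxybenzaldehyde | COc1ccc(C=O)cc1Br | starting material |
| 17 | (E)-1-[2,4-bis(benzyloxy)-6-hydroxy-3-methoxyphenyl]-3-(3-bromo-4-methoxyphenyl)prop-2-en-1-one | COc1ccc(/C=C/C(=O)c2c(O)cc(OCc3ccccc3)c(OC)c2OCc2ccccc2)cc1Br | intermediate |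
| 18 | 5,7-bis(benzyloxy)-2-(3-bromo-4-methoxyphenyl)-6-methoxy-4H-chromen-4-one | COc1ccc(-c2cc(=O)c3c(OCc4ccccc4)c(OC)c(OCc4ccccc4)cc3o2)cc1Br | intermediate |
| 19 | 7-(benzyloxy)-2-(3-bromo-4-methoxyphenyl)-5-hydroxy-6-methoxy-4H-chromen-4-one | COc1ccc(-c2cc(=O)c3c(O)c(OC)c(OCc4ccccc4)cc3o2)cc1Br | intermediate |
| 20 | 7-(benzyloxy)-2-(3-bromo-4-methoxyphenyl)-5,6-dimethoxy-4H-chromen-4-one | COc1ccc(-c2cc(=O)c3c(OC)c(OC)c(OCc4ccccc4)cc3o2)cc1Br | intermediate |
| 21 | 7-(benzyloxy)-2-(3-bromo-4-methoxyphenyl)-2,3-epoxy-5,6-dimethoxychroman-4-one (racemic) | COc1ccc(cc1Br)C12OC1C(=O)c1c(O2)cc(OCc2ccccc2)c(OC)c1OC | intermediate (not isolated) |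
| 22 | 7-(benzyloxy)-2-(3-bromo-4-methoxyphenyl)-3-hydroxy-5,6-dimethoxy-4H-chromen-4-one | COc1ccc(-c2oc3cc(OCc4ccccc4)c(OC)c(OC)c3c(=O)c2O)cc1Br | intermediate |
| 23 | 3,7-bis(benzyloxy)-2-(3-bromo-4-methoxyphenyl)-5,6-dimethoxy-4H-chromen-4-one | COc1ccc(-c2oc3cc(OCc4ccccc4)c(OC)c(OC)c3c(=O)c2OCc2ccccc2)cc1Br | intermediate |
| 24 | 9-[(3S)-4-(benzyloxy)-3-methylbutyl]-9-borabicyclo[3.3.1]nonane | B1(C2CCCC1CCC2)CC[C@H](C)COCc1ccccc1 | intermediate (not isolated) |
| 25 | 3,7-bis(benzyloxy)-2-{3-[(3S)-4-(benzyloxy)-3-methylbutyl]-4-methoxyphenyl}-5,6-dimethoxy-4H-chromen-4-one | COc1ccc(-c2oc3cc(OCc4ccccc4)c(OC)c(OC)c3c(=O)c2OCc2ccccc2)cc1CC[C@H](C)COCc1ccccc1 | intermediate |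
| 26 | 3,7-dihydroxy-2-{3-[(3S)-4-hydroxy-3-methylbutyl]-4-methoxyphenyl}-5,6-dimethoxy-4H-chromen-4-one | COc1ccc(-c2oc3cc(O)c(OC)c(OC)c3c(=O)c2O)cc1CC[C@H](C)CO | target |

**Step count:** 20 steps in total. The longest linear sequence is 15 steps (steps 6 to 20, from 7 to 26).

**Three steps most likely to fail**

Step 15 (mono-debenzylation). The danger is partial loss of the 7-O-benzyl group or incomplete reaction, which would give mixtures. The fallback sets out from 18. Both aryl benzyl ethers are removed with excess BCl3 (CH2Cl2, −78 to 0 °C) to give 2-(3-bromo-4-methoxyphenyl)-5,7-dihydroxy-6-methoxy-4H-chromen-4-one F1. Selectivity then rests on acidity instead of chelation. With BnBr (1.05 equiv) and K2CO3 in acetone only the free, acidic 7-OH is alkylated, because the 5-OH is locked in its hydrogen bond to C4=O. This comes back to the route at 19.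

Step 17 (C3 hydroxylation with DMDO). The enone double bond is epoxidised slowly, and ring A or the benzylic CH2 may be oxidised in competition. The fallback sets out from 20 and replaces electrophilic oxidation by deprotonative borylation.
- LiN(iPr)2 in THF at −78 °C gives 7-(benzyloxy)-2-(3-bromo-4-methoxyphenyl)-3-lithio-5,6-dimethoxy-4H-chromen-4-one F2.
- B(OMe)3 traps it as dimethyl [7-(benzyloxy)-2-(3-bromo-4-methoxyphenyl)-5,6-dimethoxy-4-oxo-4H-chromen-3-yl]boronate F3.
- H2O2/AcOH oxidises the C–B bond, and the fallback comes back to the route at 22.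

Step 19 (B-alkyl Suzuki–Miyaura coupling). The bromide is ortho-substituted and electron-rich, so protodeboronation or β-hydride elimination may compete. The fallback sets out from 5 and forms the bond as sp–sp2.
- Ohira–Bestmann homologation (dimethyl (1-diazo-2-oxopropyl)phosphonate, K2CO3, MeOH, 0 °C) gives (S)-{[(2-methylbut-3-yn-1-yl)oxy]methyl}benzene F4.
- Sonogashira coupling with 23 (PdCl2(PPh3)2, CuI, Et3N, DMF, 70 °C) gives 3,7-bis(benzyloxy)-2-{3-[(3S)-4-(benzyloxy)-3-methylbut-1-yn-1-yl]-4-methoxyphenyl}-5,6-dimethoxy-4H-chromen-4-one F5.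
- H2 over 10% Pd/C saturates the triple bond while cleaving the three benzyl ethers, and the fallback comes back to the route at 26.

**Further compounds**
F1 | step 15 | 2-(3-bromo-4-methoxyphenyl)-5,7-dihydroxy-6-methoxy-4H-chromen-4-one | COc1ccc(-c2cc(=O)c3c(O)c(OC)c(O)cc3o2)cc1Br
F2 | step 17 | 7-(benzyloxy)-2-(3-bromo-4-methoxyphenyl)-3-lithio-5,6-dimethoxy-4H-chromen-4-one | COc1ccc(-c2oc3cc(OCc4ccccc4)c(OC)c(OC)c3c(=O)c2[Li])cc1Br
F3 | step 17 | dimethyl [7-(benzyloxy)-2-(3-bromo-4-methoxyphenyl)-5,6-dimethoxy-4-oxo-4H-chromen-3-yl]boronate | COc1ccc(-c2oc3cc(OCc4ccccc4)c(OC)c(OC)c3c(=O)c2B(OC)OC)cc1Br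
F4 | step 19 | (S)-{[(2-methylbut-3-yn-1-yl)oxy]methyl}benzene | C#C[C@H](C)COCc1ccccc1
F5 | step 19 | 3,7-bis(benzyloxy)-2-{3-[(3S)-4-(benzyloxy)-3-methylbut-1-yn-1-yl]-4-methoxyphenyl}-5,6-dimethoxy-4H-chromen-4-one | COc1ccc(-c2oc3cc(OCc4ccccc4)c(OC)c(OC)c3c(=O)c2OCc2ccccc2)cc1C#C[C@H](C)COCc1ccccc1
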